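A direct plan would take ring B from methyl vanillate A1, make its 1,1-dimethylallyl ether A3 by palladium-catalysed O-allylation with tert-butyl 2-methylbut-3-en-2-yl carbonate A2, and condense A3 with the lithium enolate of methyl methoxyacetate A4 to the α-methoxy β-keto ester A5.
It would end by heating A5 with unprotected phloroglucinol A6: aromatic Claisen rearrangement, ketene C-acylation and cyclodehydration in one flask would close ring C last.
Its weakest steps would be:
(a) the final thermal rearrangement/pyrocondensation of A5 with A6, an untested merger at 175–240 °C on free polyphenols in which chroman closure of the o-prenylphenol, loss of the allyl group, O-acylation and coumarin formation compete, placed where all the material is at stake;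
(b) the crossed Claisen condensation of A3 with A4, because a p-alkoxybenzoate such as A3 is a poor acyl acceptor and the enolate of A4 condenses with itself;
(c) the O-allylation of A1 with A2 to the tertiary ether A3, whose branched selectivity is only kinetic, since zerovalent palladium re-ionises A3 and lets it drift to the linear prenyl ether.

**Retrosynthetic overview of the new route**
- Ring A (C4a, C5, C6, C7, C8, C8a; 5-OH peri to the C4 carbonyl, 7-OH meta to it) would be built last, in one operation, by a Danheiser benzannulation onto the γ-pyrone: diazo ketone 12 gives a pyranonylketene (C5 and C8), and silyl ynol ether 16 supplies C6, C7 and the 7-oxygen.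
- Ring C would be kojic acid: its ring oxygen, carbonyl and enolic OH become O1, C4=O and the 3-OMe, its C6 is brominated for the C2–C1' Suzuki coupling, and its CH2OH carbon is oxidised and ends as C5.
- Ring B would come from 4-bromo-2-methoxyphenol by ortho C-prenylation. Rings B and C are bought and ring A closes last, whereas the direct plan buys ring A and closes ring C last.
- Nothing is heated above 90 °C, no polyphenol is acylated, no ester enolate is condensed, and the prenyl group goes directly onto carbon. The 4'-OH stays silylated until a final fluoride step, so the o-prenylphenol never meets acid or heat.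

Key step: step 9

Abbreviations in names: TIPS = tri(propan-2-yl)silyl; Ar = 3-methoxy-5-(3-methylbut-2-en-1-yl)-4-(TIPS-oxy)phenyl.
Assumption: the parent silyl ynol ether, (ethynyloxy)tri(propan-2-yl)silane 16, is taken to be isolable and storable cold like its alkyl-substituted congeners; it would be made shortly before use.

**Step 1**
Reactants: 1 4-bromo-2-methoxyphenol; 2 1-bromo-3-methylbut-2-ene (prenyl bromide)
Product: 3 4-bromo-2-methoxy-6-(3-methylbut-2-en-1-yl)phenol
Conditions: NaH (1.05 equiv), toluene, 0 °C to rt; then 2 (1.1 equiv), rt, 16 h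
Reagents that add atoms: none
Why: Ortho C-alkylation of a phenoxide, in which the sodium salt reacts in toluene as a tight ion pair whose shielded oxygen leaves the ortho carbon to attack the allylic bromide, and C6 is the only ortho or para carbon of 1 that still carries hydrogen (C2 has OMe, C4 has Br), so rearomatisation can give only 3; no stereocentre is formed.

**Step 2**
Reactants: 3 4-bromo-2-methoxy-6-(3-methylbut-2-en-1-yl)phenol
Product: 4 [4-bromo-2-methoxy-6-(3-methylbut-2-en-1-yl)phenoxy]tri(propan-2-yl)silane
Conditions: iPr3SiOTf (1.2 equiv), 2,6-lutidine (1.5 equiv), CH2Cl2, 0 °C to rt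
Reagents that add atoms: triisopropylsilyl trifluoromethanesulfonate, CC(C)[Si](OS(=O)(=O)C(F)(F)F)(C(C)C)C(C)C
Why: Silylation of a hindered phenol with a silyl triflate and a non-nucleophilic base, the TIPS ether being chosen because it should survive aqueous phosphate, the oxoammonium oxidation and the acid chloride, keep the phenol away from the ketene of step 9, and leave at the end with fluoride under conditions that cannot close a chroman onto the prenyl group; no stereocentre is formed.

**Step 3**
Reactants: 5 kojic acid
Product: 6 2-bromo-3-hydroxy-6-(hydroxymethyl)-4H-pyran-4-one (6-bromokojic acid)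
Conditions: NBS (1.05 equiv), DMF, 0 °C to rt, dark
Reagents that add atoms: N-bromosuccinimide, O=C1CCC(=O)N1Br
Why: Electrophilic bromination of an enol, in which the 5-hydroxy group of kojic acid makes C6 the nucleophilic carbon (the position at which kojic acid takes halogens, Mannich and aldol electrophiles) whereas C3 is only the α-carbon of a vinylogous ester; no stereocentre is formed.

**Step 4**
Reactants: 6 2-bromo-3-hydroxy-6-(hydroxymethyl)-4H-pyran-4-one
Product: 7 2-bromo-6-(hydroxymethyl)-3-methoxy-4H-pyran-4-one
Conditions: MeI (1.3 equiv), K2CO3 (1.2 equiv), acetone, rt to 40 °C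
Reagents that add atoms: iodomethane, CI
Why: Williamson ether synthesis, in which carbonate deprotonates only the acidic enolic OH and not the primary alcohol, so that methylation gives the future 3-OMe of the flavone; no stereocentre is formed.

**Step 5**
Reactants: 4 [4-bromo-2-methoxy-6-(3-methylbut-2-en-1-yl)phenoxy]tri(propan-2-yl)silane; 7 2-bromo-6-(hydroxymethyl)-3-methoxy-4H-pyran-4-one
Product: 9 2-Ar-6-(hydroxymethyl)-3-methoxy-4H-pyran-4-one, via arylboronic ester 8 (not isolated)
Conditions: 4, B2pin2 (1.1 equiv), PdCl2(dppf) (3 mol %; dppf = 1,1'-bis(diphenylphosphino)ferrocene), KOAc (3 equiv), 1,4-dioxane, 90 °C, 4 h; then 7 (0.9 equiv), K3PO4 (3 equiv), H2O, 80 °C, 3 h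
Reagents that add atoms: bis(pinacolato)diboron, CC1(C)OB(OC1(C)C)B1OC(C)(C)C(C)(C)O1 (supplies only the boryl group of 8)
Why: Miyaura borylation followed in the same flask by Suzuki–Miyaura coupling, in which the unhindered aryl bromide 4 is borylated under acetate and 7, a vinylogous acyl bromide, should add readily to zerovalent palladium and couple with 8 in the presence of the free CH2OH group, forming the bond that becomes C2–C1' of the flavone; no stereocentre is formed.

**Step 6**
Reactants: 9 2-Ar-6-(hydroxymethyl)-3-methoxy-4H-pyran-4-one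
Product: 10 6-Ar-5-methoxy-4-oxo-4H-pyran-2-carboxylic acid
Conditions: TEMPO (2,2,6,6-tetramethylpiperidin-1-oxyl, 0.2 equiv), PhI(OAc)2 (2.2 equiv), MeCN–H2O (1:1), rt
Reagents that add atoms: water, O
Why: Oxoammonium (TEMPO) oxidation with PhI(OAc)2 as the terminal oxidant, in which the heteroaryl carbinol is oxidised to the aldehyde and its hydrate (water supplies the second oxygen) on to the acid, under conditions that leave the trisubstituted alkene, the aryl silyl ether and the pyranone untouched; no stereocentre is formed.

**Step 7**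
Reactants: 10 6-Ar-5-methoxy-4-oxo-4H-pyran-2-carboxylic acid
Product: 12 2-Ar-6-(diazoacetyl)-3-methoxy-4H-pyran-4-one, via acid chloride 11 (not isolated)
Conditions: 1-chloro-N,N,2-trimethylprop-1-en-1-amine (1.1 equiv), CH2Cl2, 0 °C to rt, 1 h; then Me3SiCHN2 (2 M in hexanes, 2.0 equiv), MeCN–THF, 0 °C to rt; aq. NaHCO3
Reagents that add atoms: (trimethylsilyl)diazomethane, C[Si](C)(C)C=[N+]=[N-]; 1-chloro-N,N,2-trimethylprop-1-en-1-amine, CC(C)=C(Cl)N(C)C (supplies only the chlorine of 11)
Why: First stage of an Arndt–Eistert sequence, in which the α-chloroenamine makes the acid chloride under neutral conditions, so that no HCl can add to the prenyl group, and C-acylation of (trimethylsilyl)diazomethane followed by loss of the silyl group to chloride gives the diazo ketone; no stereocentre is formed.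

**Step 8**
Reactants: 13 acetylene
Product: 16 (ethynyloxy)tri(propan-2-yl)silane, via lithium acetylide 14 (not isolated), via lithium ethynolate 15 (not isolated)
Conditions: 13 (excess, saturated in THF), n-BuLi (1.0 equiv), −78 °C; LiOOtBu [from t-BuOOH (1.0 equiv) and LiN(SiMe3)2 (1.0 equiv), THF, −78 °C], −78 to −20 °C; iPr3SiOTf (1.0 equiv), −78 to 0 °C; pentane extraction, bulb-to-bulb distillation
Reagents that add atoms: lithium tert-butyl peroxide, [Li+].[O-]OC(C)(C)C (made in the flask from tert-butyl hydroperoxide, CC(C)(C)OO); triisopropylsilyl trifluoromethanesulfonate, CC(C)[Si](OS(=O)(=O)C(F)(F)F)(C(C)C)C(C)C; n-butyllithium, [Li]CCCC (supplies only the lithium of 14 and 15)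
Why: Oxidation of a lithium acetylide with a lithium alkyl peroxide (attack of the acetylide on the O–O bond gives the ynolate and LiOtBu) followed by O-silylation, the established route from 1-alkynes to silyl ynol ethers, applied here to acetylene itself, with the bulky silyl triflate expected to favour O- over C-silylation and to slow the 1,3-shift to the silylketene; no stereocentre is formed.

**Step 9**
Reactants: 12 2-Ar-6-(diazoacetyl)-3-methoxy-4H-pyran-4-one; 16 (ethynyloxy)tri(propan-2-yl)silane
Product: 21 2-Ar-5-hydroxy-3-methoxy-7-(TIPS-oxy)-4H-chromen-4-one, via pyranonylketene 17 (not isolated), via cyclobutenone 18 (not isolated), via dienylketene 19 (not isolated), via 4aH-dienone 20 (not isolated)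
Conditions: 12, 16 (2.5 equiv), ClCH2CH2Cl (0.02 M), blue LED (450 nm), 20 °C, until N2 evolution stops; then 80 °C, 3 h, in the dark
Reagents that add atoms: none
Why: Danheiser benzannulation in its diazo ketone form: light of 450 nm is absorbed only by the diazo ketone, and loss of N2 with 1,2-shift of the pyranonyl group (Wolff rearrangement) gives ketene 17, whose ketene carbon is the former carboxyl carbon (future C5) and whose CH, now bonded to the ring, is the future C8. The polarised ynol ether 16 adds its CH terminus to the ketene carbon in a regioselective [2+2] cycloaddition (bonds C5–C6 and C7–C8) to give cyclobutenone 18, and at 80 °C reversible 4π electrocyclic opening of 18 gives dienylketene 19. Ring A then closes by 6π electrocyclisation of the isomer of 19 that holds ketene and pyranone cis, onto the only C–H carbon of the pyranone next to the chain (bond C5–C4a), and dienone 20, a β-diketone, enolises at once to the phenol. The closest known cases are the photochemical Wolff benzannulations of α,β-unsaturated and heteroaryl diazo ketones with silyl ynol ethers, which give resorcinol monosilyl ethers of exactly this pattern, and the γ-pyrone double bond, only weakly aromatic, should enter the electrocyclisation more easily than the benzene and furan rings of those cases. The regiochemistry needed (OH at C5, OSi at C7, H at C6 and C8) is secured by the polarity of 16 and by the single ring position open to closure; the chemoselectivity is secured because 12 has no free OH (the 4'-OH is silylated) and because the new 5-OH is hydrogen-bonded to the C4 carbonyl and is a poor trap for ketene. No stereocentre remains, since the centres of 18 and 20 are lost on ring opening and enolisation.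

**Step 10**
Reactants: 21 2-Ar-5-hydroxy-3-methoxy-7-(TIPS-oxy)-4H-chromen-4-one
Product: 22 dodoviscin J
Conditions: Bu4NF (2.5 equiv), AcOH (2.5 equiv), THF, 0 °C to rt
Reagents that add atoms: none
Why: Fluoride cleavage of two aryl silyl ethers, buffered with acetic acid so that the flavone meets neither strong base nor any acid strong enough to close the freed 4'-OH onto the prenyl group as a chroman; the product is achiral.

**Compound list**
1 | 4-bromo-2-methoxyphenol | COc1cc(Br)ccc1O | starting material
2 | 1-bromo-3-methylbut-2-ene (prenyl bromide) | CC(C)=CCBr | starting material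
3 | 4-bromo-2-methoxy-6-(3-methylbut-2-en-1-yl)phenol | COc1cc(Br)cc(CC=C(C)C)c1O | intermediate
4 | [4-bromo-2-methoxy-6-(3-methylbut-2-en-1-yl)phenoxy]tri(propan-2-yl)silane | COc1cc(Br)cc(CC=C(C)C)c1O[Si](C(C)C)(C(C)C)C(C)C | intermediate
5 | kojic acid (5-hydroxy-2-(hydroxymethyl)-4H-pyran-4-one) | O=c1cc(CO)occ1O | starting material
6 | 2-bromo-3-hydroxy-6-(hydroxymethyl)-4H-pyran-4-one (6-bromokojic acid) | O=c1cc(CO)oc(Br)c1O | intermediate
7 | 2-bromo-6-(hydroxymethyl)-3-methoxy-4H-pyran-4-one | COc1c(Br)oc(CO)cc1=O | intermediate
8 | 2-Ar-4,4,5,5-tetramethyl-1,3,2-dioxaborolane | COc1cc(B2OC(C)(C)C(C)(C)O2)cc(CC=C(C)C)c1O[Si](C(C)C)(C(C)C)C(C)C | intermediate (not isolated)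
9 | 2-Ar-6-(hydroxymethyl)-3-methoxy-4H-pyran-4-one | COc1cc(-c2oc(CO)cc(=O)c2OC)cc(CC=C(C)C)c1O[Si](C(C)C)(C(C)C)C(C)C | intermediate
10 | 6-Ar-5-methoxy-4-oxo-4H-pyran-2-carboxylic acid | COc1cc(-c2oc(C(=O)O)cc(=O)c2OC)cc(CC=C(C)C)c1O[Si](C(C)C)(C(C)C)C(C)C | intermediate
11 | 6-Ar-5-methoxy-4-oxo-4H-pyran-2-carbonyl chloride | COc1cc(-c2oc(C(=O)Cl)cc(=O)c2OC)cc(CC=C(C)C)c1O[Si](C(C)C)(C(C)C)C(C)C | intermediate (not isolated)
12 | 2-Ar-6-(diazoacetyl)-3-methoxy-4H-pyran-4-one | COc1cc(-c2oc(C(=O)C=[N+]=[N-])cc(=O)c2OC)cc(CC=C(C)C)c1O[Si](C(C)C)(C(C)C)C(C)C | intermediate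
13 | acetylene (ethyne) | C#C | starting material
14 | lithium acetylide | [Li+].[C-]#C | intermediate (not isolated)
15 | lithium ethynolate | [Li+].[O-]C#C | intermediate (not isolated)
16 | (ethynyloxy)tri(propan-2-yl)silane | C#CO[Si](C(C)C)(C(C)C)C(C)C | intermediate
17 | 2-Ar-3-methoxy-6-(2-oxoethenyl)-4H-pyran-4-one (pyranonylketene) | COc1cc(-c2oc(C=C=O)cc(=O)c2OC)cc(CC=C(C)C)c1O[Si](C(C)C)(C(C)C)C(C)C | intermediate (not isolated)
18 | 2-Ar-3-methoxy-6-[4-oxo-2-(TIPS-oxy)cyclobut-2-en-1-yl]-4H-pyran-4-one (racemic) | COc1cc(-c2oc(C3C(=O)C=C3O[Si](C(C)C)(C(C)C)C(C)C)cc(=O)c2OC)cc(CC=C(C)C)c1O[Si](C(C)C)(C(C)C)C(C)C | intermediate (not isolated)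
19 | 2-Ar-3-methoxy-6-[4-oxo-2-(TIPS-oxy)buta-1,3-dien-1-yl]-4H-pyran-4-one, pyranone ring and ketene CH cis on the C1=C2 bond of the chain | COc1cc(-c2oc(/C=C(O[Si](C(C)C)(C(C)C)C(C)C)\C=C=O)cc(=O)c2OC)cc(CC=C(C)C)c1O[Si](C(C)C)(C(C)C)C(C)C | intermediate (not isolated)
20 | 2-Ar-3-methoxy-7-(TIPS-oxy)-4aH-chromene-4,5-dione (racemic) | COc1cc(C2=C(OC)C(=O)C3C(=O)C=C(O[Si](C(C)C)(C(C)C)C(C)C)C=C3O2)cc(CC=C(C)C)c1O[Si](C(C)C)(C(C)C)C(C)C | intermediate (not isolated)
21 | 2-Ar-5-hydroxy-3-methoxy-7-(TIPS-oxy)-4H-chromen-4-one | COc1cc(-c2oc3cc(O[Si](C(C)C)(C(C)C)C(C)C)cc(O)c3c(=O)c2OC)cc(CC=C(C)C)c1O[Si](C(C)C)(C(C)C)C(C)C | intermediate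
22 | dodoviscin J (5,7-dihydroxy-2-[4-hydroxy-3-methoxy-5-(3-methylbut-2-en-1-yl)phenyl]-3-methoxy-4H-chromen-4-one, achiral) | COc1cc(-c2oc3cc(O)cc(O)c3c(=O)c2OC)cc(CC=C(C)C)c1O | target

Total step count: 10.
Longest linear sequence: 7 steps (steps 1, 2, 5, 6, 7, 9 and 10, from 1).

**Steps most likely to fail**

1. Step 9 (benzannulation).
   - What may go wrong: in the light-driven stage the ketene could be intercepted by unchanged diazo ketone before it meets 16, or light absorbed by the aryl pyranone could trigger hydrogen abstraction from the 3-methoxy group. The material would then be lost before the thermal stage.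
   - Fallback (no light and no diazo compound in the annulation flask): it sets out from 12 and comes back at 21. 12 would be rearranged in the dark with AgO2CPh (0.1 equiv) and Et3N in THF–H2O at rt (Arndt–Eistert homologation) to 2-(6-Ar-5-methoxy-4-oxo-4H-pyran-2-yl)acetic acid F1, which would be carried on without heating because a pyranonylacetic acid can lose CO2 when warmed. 1-Chloro-N,N,2-trimethylprop-1-en-1-amine would convert F1 into 2-(6-Ar-5-methoxy-4-oxo-4H-pyran-2-yl)acetyl chloride F2. Slow addition of Et3N to F2 and 16 (3 equiv) in toluene at rt would give ketene 17 by dehydrochlorination, the usual thermal entry into arylketene–alkyne benzannulations. Cyclobutenone 18 would form in the dark, and warming to 80–110 °C would lead through 19 and 20 to 21.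

2. Step 8 (silyl ynol ether).
   - What may go wrong: monolithium acetylide could disproportionate to dilithium acetylide on warming before it is oxidised, or the parent ynolate could be deprotonated or silylated on carbon, so that little 16 is obtained.
   - Fallback: it replaces acetylene 13 by commercial ethynyltrimethylsilane F3 and comes back at 16. F3 would be lithiated and oxidised in the same way to lithium 2-(trimethylsilyl)ethynolate F4, a well-behaved ynolate that cannot disproportionate. O-Silylation with the bulky iPr3SiOTf would give trimethyl{[(TIPS)oxy]ethynyl}silane F5, and the alkynyl SiMe3 group would be removed with K2CO3 in MeOH at 0 °C to give 16.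

3. Step 1 (C-prenylation).
   - What may go wrong: O-alkylation of the ambident phenoxide, and attack through the tertiary end of the allyl unit, could outrun ortho C-alkylation.
   - Fallback: it sets out from 1 and comes back at 3. 1 would be O-allylated (allyl bromide, K2CO3, acetone) to 4-bromo-2-methoxy-1-(prop-2-en-1-yloxy)benzene F6. Aromatic Claisen rearrangement (N,N-diethylaniline, 190 °C; only C6 is free) would give 4-bromo-2-methoxy-6-(prop-2-en-1-yl)phenol F7. Cross-metathesis of F7 with 2-methylbut-2-ene (second-generation Grubbs catalyst, CH2Cl2, 40 °C) would give 3.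

**Further compounds**
F1 | step 9 | 2-(6-Ar-5-methoxy-4-oxo-4H-pyran-2-yl)acetic acid | COc1cc(-c2oc(CC(=O)O)cc(=O)c2OC)cc(CC=C(C)C)c1O[Si](C(C)C)(C(C)C)C(C)C
F2 | step 9 | 2-(6-Ar-5-methoxy-4-oxo-4H-pyran-2-yl)acetyl chloride | COc1cc(-c2oc(CC(=O)Cl)cc(=O)c2OC)cc(CC=C(C)C)c1O[Si](C(C)C)(C(C)C)C(C)C
F3 | step 8 | ethynyltrimethylsilane | C#C[Si](C)(C)C
F4 | step 8 | lithium 2-(trimethylsilyl)ethynolate | [Li+].[O-]C#C[Si](C)(C)C
F5 | step 8 | trimethyl{[(TIPS)oxy]ethynyl}silane | C[Si](C)(C)C#CO[Si](C(C)C)(C(C)C)C(C)C
F6 | step 1 | 4-bromo-2-methoxy-1-(prop-2-en-1-yloxy)benzene | C=CCOc1ccc(Br)cc1OC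
F7 | step 1 | 4-bromo-2-methoxy-6-(prop-2-en-1-yl)phenol | C=CCc1cc(Br)cc(OC)c1O
A1 | direct plan | methyl vanillate (methyl 4-hydroxy-3-methoxybenzoate) | COC(=O)c1ccc(O)c(OC)c1
A2 | direct plan | tert-butyl 2-methylbut-3-en-2-yl carbonate | CC(C)(C)OC(=O)OC(C)(C)C=C
A3 | direct plan | methyl 3-methoxy-4-[(2-methylbut-3-en-2-yl)oxy]benzoate | COC(=O)c1ccc(OC(C)(C)C=C)c(OC)c1
A4 | direct plan | methyl methoxyacetate | COCC(=O)OC
A5 | direct plan | methyl 2-methoxy-3-{3-methoxy-4-[(2-methylbut-3-en-2-yl)oxy]phenyl}-3-oxopropanoate (racemic) | COC(=O)C(OC)C(=O)c1ccc(OC(C)(C)C=C)c(OC)c1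
A6 | direct plan | phloroglucinol (benzene-1,3,5-triol) | Oc1cc(O)cc(O)c1
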